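## Retrosynthetic overview
1. Ring labels: A and C are the chromone benzene and pyranone, B and D are the isocoumarin benzene and δ-lactone. The bridge CH2 is not made by joining two arenes. Ring B is built new on a side chain of the chromone.
2. Last step: rings B and D form together by Diels–Alder reaction, aromatisation and lactonisation. The partners are a 1-methoxy-1,3-bis(silyloxy)diene carrying CH2-chromone at its terminus and ethyl (R)-5-hydroxyhex-2-ynoate.
3. The diene comes from the β-keto ester ArCH2CH2COCH(Me)CO2Me, made by Heck arylation/isomerisation of 6-iodoeugenin with the acrolein–methyl propionate aldol.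
4. 6-Iodoeugenin comes from eugenin, which comes from symmetric 2',6'-dihydroxy-4'-methoxyacetophenone and ethyl acetate. The ynoate comes from ethyl propiolate and (R)-propylene oxide, the source of the only stereocentre.
5. Ring order: A is bought, C closes in step 1, and B and D close together in step 6.

Assumption: 2',6'-dihydroxy-4'-methoxyacetophenone (4-O-methylphloroacetophenone) is taken as a catalogue chemical. Chromone and isocoumarin atoms carry their usual locants.

## Route

Step 1
Reactants: 1 2',6'-dihydroxy-4'-methoxyacetophenone; 2 ethyl acetate (excess)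
Product: 4 eugenin (5-hydroxy-7-methoxy-2-methyl-4H-chromen-4-one), via 1,3-diketone 3 (not isolated)
Conditions: NaH (5 equiv), THF, reflux; then conc. HCl, MeOH, reflux
Reagents that add atoms: none
Why: Crossed Claisen condensation of the acetophenone polyanion with ethyl acetate gives the 1,3-diketone and acid cyclodehydration closes ring C, and because the two phenols of 1 are equivalent by symmetry only one chromone can form and no stereocentre is created.

Step 2
Reactants: 4 eugenin
Product: 5 6-iodoeugenin (5-hydroxy-6-iodo-7-methoxy-2-methyl-4H-chromen-4-one)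
Conditions: NIS (1.05 equiv), DMF, rt, dark
Reagents that add atoms: N-iodosuccinimide (NIS), O=C1CCC(=O)N1I
Why: Electrophilic aromatic iodination, in which 5-hydroxy-7-alkoxychromones and -flavones with a free, hydrogen-bonded 5-OH react with NIS under neutral conditions at C6 (ortho to the phenol) rather than C8, so the future bridge position is fixed here.

Step 3
Reactants: 6 methyl propionate; 7 acrolein
Product: 9 methyl 3-hydroxy-2-methylpent-4-enoate (racemic syn/anti mixture), via lithium enolate 8 (not isolated)
Conditions: LiN(iPr)2 (LDA, commercial solution), THF, −78 °C; then 7; AcOH quench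
Reagents that add atoms: none
Why: Lithium-enolate aldol addition (clean 1,2-addition to acrolein at low temperature), with the stereoisomer mixture used as such because both new stereocentres are erased in steps 4 and 6.

Step 4
Reactants: 5 6-iodoeugenin; 9 methyl 3-hydroxy-2-methylpent-4-enoate
Product: 11 methyl 5-(5-hydroxy-7-methoxy-2-methyl-4-oxo-4H-chromen-6-yl)-2-methyl-3-oxopentanoate (racemic), via Heck enol 10 (not isolated)
Conditions: Pd(OAc)2 (5 mol %), n-Bu4NCl, NaHCO3, DMF, 70 °C
Reagents that add atoms: none
Why: Heck arylation of a secondary allylic alcohol under Jeffery conditions, where aryl transfer to the terminal alkene carbon, β-hydride elimination toward the carbinol C–H and enol–ketone tautomerisation give the saturated β-keto ester directly, placing the future bridge CH2 on C6 without a benzylic halide, and the racemic α-stereocentre is erased in step 6.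

Step 5
Reactants: 12 ethyl propiolate; 13 (R)-propylene oxide
Product: 15 ethyl (R)-5-hydroxyhex-2-ynoate, via lithium acetylide 14 (not isolated)
Conditions: n-BuLi, THF, −78 °C; BF3·OEt2; then 13, −78 °C; H2O quench
Reagents that add atoms: none
Why: Yamaguchi–Hirao alkynylation, in which the BF3-activated epoxide is opened by SN2 attack at its unsubstituted carbon, so the C–O stereocentre of (R)-propylene oxide is untouched and becomes C3 of the target with R configuration.

Step 6
Reactants: 11 β-keto ester; 15 ethyl (R)-5-hydroxyhex-2-ynoate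
Product: 20 (R)-6,8-dihydroxy-5-[(5-hydroxy-7-methoxy-2-methyl-4-oxo-4H-chromen-6-yl)methyl]-3,7-dimethyl-3,4-dihydro-1H-isochromen-1-one (CNP0180307.1), via tris-silyl diene 16 (not isolated), via silyl ether 17 (not isolated), via cyclohexadiene adduct 18 (not isolated), via hydroxy ester 19 (not isolated)
Conditions: 11, Et3N (8 equiv), TMSOTf (3.5 equiv), toluene, 0 °C to rt; add 15 (1.5 equiv) and TMSOTf (1.6 equiv), 0 °C, 20 min; cannulate off the Et3NH·OTf layer, concentrate; 135 °C, sealed tube, 36 h; then 2 M HCl, THF, 50 °C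
Reagents that add atoms: none
Why: Soft enolisation gives a Chan/Brassard-type 1-methoxy-1,3-bis(silyloxy)diene whose most nucleophilic terminus (the CH bearing the CH2-chromone) bonds to the β-carbon of the alkynoate in a normal-demand Diels–Alder reaction (a stepwise Mukaiyama–Michael/Dieckmann path closes the same ring), after which acid removes the silyl groups, the C8 hemiketal loses methanol to aromatise ring B and the freed (R)-alcohol lactonises onto the neighbouring ester by acyl–oxygen cleavage, so rings B and D form together, all six substituents are placed by the cycloaddition regiochemistry and the stereocentre is retained.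

## Compound list
1 | 2',6'-dihydroxy-4'-methoxyacetophenone | CC(=O)c1c(O)cc(OC)cc1O | starting material
2 | ethyl acetate | CCOC(C)=O | starting material
3 | 1-(2,6-dihydroxy-4-methoxyphenyl)butane-1,3-dione (not isolated) | CC(=O)CC(=O)c1c(O)cc(OC)cc1O | intermediate
4 | eugenin, 5-hydroxy-7-methoxy-2-methyl-4H-chromen-4-one | Cc1cc(=O)c2c(O)cc(OC)cc2o1 | intermediate
5 | 6-iodoeugenin, 5-hydroxy-6-iodo-7-methoxy-2-methyl-4H-chromen-4-one | Cc1cc(=O)c2c(O)c(I)c(OC)cc2o1 | intermediate
6 | methyl propionate | CCC(=O)OC | starting material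
7 | acrolein | C=CC=O | starting material
8 | lithium enolate of methyl propionate (not isolated) | CC=C([O-])OC.[Li+] | intermediate
9 | methyl 3-hydroxy-2-methylpent-4-enoate (racemic, syn/anti mixture) | COC(=O)C(C)C(O)C=C | intermediate
10 | methyl 3-hydroxy-5-(5-hydroxy-7-methoxy-2-methyl-4-oxo-4H-chromen-6-yl)-2-methylpent-3-enoate, Heck enol (not isolated) | COC(=O)C(C)C(O)=CCc1c(OC)cc2oc(C)cc(=O)c2c1O | intermediate
11 | methyl 5-(5-hydroxy-7-methoxy-2-methyl-4-oxo-4H-chromen-6-yl)-2-methyl-3-oxopentanoate (racemic) | COC(=O)C(C)C(=O)CCc1c(OC)cc2oc(C)cc(=O)c2c1O | intermediate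
12 | ethyl propiolate | C#CC(=O)OCC | starting material
13 | (R)-propylene oxide | C[C@@H]1CO1 | starting material
14 | ethyl 3-lithiopropiolate (not isolated) | [Li]C#CC(=O)OCC | intermediate
15 | ethyl (R)-5-hydroxyhex-2-ynoate | CCOC(=O)C#CC[C@@H](C)O | intermediate
16 | 6-[(3Z)-5-methoxy-4-methyl-3,5-bis(trimethylsilyloxy)penta-2,4-dienyl]-7-methoxy-2-methyl-5-(trimethylsilyloxy)chromen-4-one, ketene acetal E/Z mixture (not isolated) | COC(O[Si](C)(C)C)=C(C)/C(O[Si](C)(C)C)=C/Cc1c(OC)cc2oc(C)cc(=O)c2c1O[Si](C)(C)C | intermediate
17 | ethyl (R)-5-(trimethylsilyloxy)hex-2-ynoate (not isolated) | CCOC(=O)C#CC[C@@H](C)O[Si](C)(C)C | intermediate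
18 | cyclohexa-1,4-diene Diels–Alder adduct, mixture at the two new ring stereocentres, side chain R (not isolated) | CCOC(=O)C1=C(C[C@@H](C)O[Si](C)(C)C)C(Cc2c(OC)cc3oc(C)cc(=O)c3c2O[Si](C)(C)C)C(O[Si](C)(C)C)=C(C)C1(OC)O[Si](C)(C)C | intermediate
19 | ethyl 2,4-dihydroxy-5-[(5-hydroxy-7-methoxy-2-methyl-4-oxo-4H-chromen-6-yl)methyl]-6-[(R)-2-hydroxypropyl]-3-methylbenzoate (not isolated) | CCOC(=O)c1c(O)c(C)c(O)c(Cc2c(OC)cc3oc(C)cc(=O)c3c2O)c1C[C@@H](C)O | intermediate
20 | (R)-6,8-dihydroxy-5-[(5-hydroxy-7-methoxy-2-methyl-4-oxo-4H-chromen-6-yl)methyl]-3,7-dimethyl-3,4-dihydro-1H-isochromen-1-one | COc1cc2oc(C)cc(=O)c2c(O)c1Cc1c(O)c(C)c(O)c2c1C[C@@H](C)OC2=O | target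

## Step count and risks
Total step count: 6.
Longest linear sequence: 4 steps (steps 1, 2, 4 and 6).

**Step 6 (highest risk).** A fully substituted diene must add to a β-alkyl alkynoate to give a hexasubstituted benzene. Transient silylation of the pyranone carbonyl may also compete. The exocyclic diene that would arise from this is locked s-trans, cannot cycloadd, and reverts on acid work-up.

The fallback sets out from 15 (as its silyl ether 17) and from 4, and comes back at 20. Rings B and D are still made together, but on a small and much less hindered diene, and the two halves are joined afterwards. Commercial 2-methylcyclohexane-1,3-dione is bis-silylated (TMSOTf, Et3N) to 2-methyl-1,3-bis(trimethylsilyloxy)cyclohexa-1,3-diene F1. Its Alder–Rickert reaction with 17 (neat, 150 °C, cycloaddition then loss of ethene), followed by HCl work-up, gives (R)-6,8-dihydroxy-3,7-dimethyl-3,4-dihydro-1H-isochromen-1-one F2. Compound 4 is aminomethylated with dimethylmethyleneiminium iodide to 6-[(dimethylamino)methyl]-5-hydroxy-7-methoxy-2-methyl-4H-chromen-4-one F3. Heating F2 with F3 in dioxane expels dimethylamine. The resulting ortho-quinone methide is captured by C5 of F2, its only free ring carbon, to give 20.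

**Step 4.** The aryl iodide is flanked by OH and OMe. The allylic alcohol can also isomerise or dehydrate before it couples.

The fallback sets out from 5 and comes back at 11. It replaces alkene insertion by conjugate addition to an ortho-quinone methide. Stille coupling of 5 with (tributylstannyl)methanol (Pd(PPh3)4, dioxane, 90 °C) gives 5-hydroxy-6-(hydroxymethyl)-7-methoxy-2-methyl-4H-chromen-4-one F4. Commercial methyl 2-methylacetoacetate with TMSOTf and Et3N gives 1-methoxy-2-methyl-1,3-bis(trimethylsilyloxy)buta-1,3-diene F5. BF3·OEt2 in CH2Cl2 at −40 °C ionises F4 to its ortho-quinone methide, which F5 attacks through its terminal CH2 (vinylogous Mukaiyama–Michael addition). Dilute acid then gives 11.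

**Step 2.** The risk is C6 against C8 selectivity, together with over-iodination.

The fallback sets out from 4 and comes back at 11, bypassing steps 2 to 4. It fixes C6 by a sigmatropic shift instead of by electrophilic selectivity. O-Allylation of 4 (allyl bromide, K2CO3, DMF, 70 °C) gives 5-(allyloxy)-7-methoxy-2-methyl-4H-chromen-4-one F6. Its aromatic Claisen rearrangement (N,N-diethylaniline, 200 °C) can deliver the allyl group only to C6, the single ortho position, giving 6-allyl-5-hydroxy-7-methoxy-2-methyl-4H-chromen-4-one F7. Hydroboration–oxidation (9-BBN, then NaBO3) gives 5-hydroxy-6-(3-hydroxypropyl)-7-methoxy-2-methyl-4H-chromen-4-one F8. Dess–Martin oxidation gives 3-(5-hydroxy-7-methoxy-2-methyl-4-oxo-4H-chromen-6-yl)propanal F9. Roskamp homologation of F9 with methyl 2-diazopropanoate (Sc(OTf)3 or SnCl2 cat., CH2Cl2) gives 11.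

## Further compounds
F1 | step 6 | 2-methyl-1,3-bis(trimethylsilyloxy)cyclohexa-1,3-diene | CC1=C(O[Si](C)(C)C)CCC=C1O[Si](C)(C)C
F2 | step 6 | (R)-6,8-dihydroxy-3,7-dimethyl-3,4-dihydro-1H-isochromen-1-one | C[C@@H]1Cc2cc(O)c(C)c(O)c2C(=O)O1
F3 | step 6 | 6-[(dimethylamino)methyl]-5-hydroxy-7-methoxy-2-methyl-4H-chromen-4-one | CN(C)Cc1c(OC)cc2oc(C)cc(=O)c2c1O
F4 | step 4 | 5-hydroxy-6-(hydroxymethyl)-7-methoxy-2-methyl-4H-chromen-4-one | OCc1c(OC)cc2oc(C)cc(=O)c2c1O
F5 | step 4 | 1-methoxy-2-methyl-1,3-bis(trimethylsilyloxy)buta-1,3-diene | COC(O[Si](C)(C)C)=C(C)C(=C)O[Si](C)(C)C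
F6 | step 2 | 5-(allyloxy)-7-methoxy-2-methyl-4H-chromen-4-one | C=CCOc1cc(OC)cc2oc(C)cc(=O)c12
F7 | step 2 | 6-allyl-5-hydroxy-7-methoxy-2-methyl-4H-chromen-4-one | C=CCc1c(OC)cc2oc(C)cc(=O)c2c1O
F8 | step 2 | 5-hydroxy-6-(3-hydroxypropyl)-7-methoxy-2-methyl-4H-chromen-4-one | OCCCc1c(OC)cc2oc(C)cc(=O)c2c1O
F9 | step 2 | 3-(5-hydroxy-7-methoxy-2-methyl-4-oxo-4H-chromen-6-yl)propanal | O=CCCc1c(OC)cc2oc(C)cc(=O)c2c1O
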